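**Retrosynthetic overview**

- Target 11 comes from carbinol 10 by loss of three methoxymethyl (MOM) ethers, and 10 from allylic boronate 9 by C2'–B to C2'–OH oxidation with retention.
- 9 is assembled in one operation from vinylboronate 6, alkenyllithium 7 and aryl bromide 5. The vinyl group of 6 supplies C1' and C2'. C2'–C3' forms by alkenyl migration from boron, and ring carbon C3–C1' by reductive elimination at palladium. The chiral ligand sets C2'.
- 7 is generated in the flask of the key step by Shapiro reaction of trisylhydrazone 2, made from sulcatone (1). 5 comes from 2,4,6-trihydroxybenzophenone (3) by MOM protection (4) and monobromination.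
- The strategy rests on the ArCH2(C1')–CH(OH)(C2')–C3'(=CH2) array: a two-carbon unit between ring carbon C3 of the trioxygenated benzoyl ring and the 1,1-disubstituted alkenyl carbon C3', with the heteroatom on C2'.
- No ring is formed; both benzene rings come intact from 3.

Key step: step 4

Assumption: the sense of induction is taken by analogy with known conjunctive couplings, in which the (Sp,Sp) ligand named in step 4 is expected to place boron, migrating group and CH2Ar as in 9; if the opposite sense were found, the (Rp,Rp) enantiomer of the ligand would be used with no other change.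

**Step 1**
Reactants: 1 6-methylhept-5-en-2-one (sulcatone)
Product: 2 (E)-N'-(6-methylhept-5-en-2-ylidene)-2,4,6-triisopropylbenzenesulfonohydrazide
Conditions: 2,4,6-triisopropylbenzenesulfonyl hydrazide (1.0 equiv), conc. HCl (cat.), MeOH, rt; crystallised and dried in vacuo
Reagents that add atoms: 2,4,6-triisopropylbenzenesulfonyl hydrazide, CC(C)c1cc(C(C)C)c(S(=O)(=O)NN)c(C(C)C)c1
Why: Acid-catalysed hydrazone formation from a methyl ketone should give the crystalline trisylhydrazone, mainly as the E isomer with the sulfonamide nitrogen syn to the methyl group.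

**Step 2**
Reactants: 3 2,4,6-trihydroxybenzophenone
Product: 4 phenyl[2,4,6-tris(methoxymethoxy)phenyl]methanone
Conditions: NaH (3.6 equiv), MOMCl (3.6 equiv), DMF, 0 °C → rt
Reagents that add atoms: chloromethyl methyl ether, COCCl
Why: Williamson O-alkylation of the phenoxides with a hard alkylating agent should protect all three hydroxyls, the strong base overcoming the hydrogen bond of the hydroxyls ortho to the carbonyl.

**Step 3**
Reactants: 4 phenyl[2,4,6-tris(methoxymethoxy)phenyl]methanone
Product: 5 [3-bromo-2,4,6-tris(methoxymethoxy)phenyl](phenyl)methanone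
Conditions: NBS (1.0 equiv), MeCN, 0 °C → rt, dark
Reagents that add atoms: N-bromosuccinimide, O=C1CCC(=O)N1Br
Why: Electrophilic aromatic bromination at one of the two equivalent ring CH positions, each activated by two ortho alkoxy groups, should stop at the monobromide with one equivalent of reagent under neutral conditions that leave the MOM ethers intact.

**Step 4**
Reactants: 2 sulcatone trisylhydrazone; 6 vinylboronic acid pinacol ester; 5 [3-bromo-2,4,6-tris(methoxymethoxy)phenyl](phenyl)methanone
Product: 9 [3-[(2R)-7-methyl-3-methylidene-2-(4,4,5,5-tetramethyl-1,3,2-dioxaborolan-2-yl)oct-6-en-1-yl]-2,4,6-tris(methoxymethoxy)phenyl](phenyl)methanone, via alkenyllithium 7 (not isolated), via lithium borate 8 (not isolated)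
Conditions: 2 (1.30 equiv), n-BuLi (2.55 equiv, titrated), THF, −78 → 0 °C until N2 evolution stops; −78 °C, 6 (1.35 equiv), → rt; then 5 (1.00 equiv), Pd(OAc)2 (5 mol%), (Sp,Sp)-1,1'-bis[bis(4-methoxy-3,5-dimethylphenyl)phosphino]-2,2'-bis[(R)-α-(dimethylamino)benzyl]ferrocene (6 mol%), NaOTf (3 equiv), THF, 60 °C
Reagents that add atoms: n-butyllithium, [Li]CCCC (lithium of 7 and 8 only; no atom of it remains in 9)
Why: Shapiro reaction of 2 (deprotonation of N–H and of the syn methyl group, then loss of sulfinate and N2 at 0 °C) gives the less substituted alkenyllithium 7, which adds to the boron of 6 to form the four-coordinate bis(alkenyl)borate 8. Zerovalent palladium, formed from Pd(OAc)2 and the bisphosphine, inserts into the C–Br bond of 5; NaOTf removes bromide, the cationic arylpalladium binds the unsubstituted vinyl group of 8, the alkenyl group shifts from boron to C2' as C1' bonds to palladium, and reductive elimination joins C1' to the ring carbon. The closest known reaction type is the palladium-catalysed enantioselective conjunctive cross-coupling of bis(alkenyl)borates with aryl triflates and halides, which gives allylic boronates; one-pot Shapiro–borylation–Suzuki sequences are also known, which suggests that the lithium arenesulfinate left in the flask is tolerated by palladium coupling. No ring is closed, and the one new stereocentre, C2', is set by the chiral ferrocenyl bisphosphine, which selects the enantioface of the palladium-bound vinyl group during the metallate shift and should give the R boronate. The step needs the α-substituted alkenyl group, not the vinyl group, to migrate; this is secured because the unsubstituted vinyl group is the better π-ligand for palladium and the 1,1-disubstituted alkenyl group the poorer one. It also needs the borate to react by this path rather than by direct alkenyl transfer to palladium, which the chelating ligand and the weakly bound triflate favour, and the benzophenone carbonyl meets only the borate because 6 is kept in slight excess over 7 and n-BuLi is held just under two equivalents per 2.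

**Step 5**
Reactants: 9 (R)-allylic pinacol boronate
Product: 10 [3-[(2R)-2-hydroxy-7-methyl-3-methylideneoct-6-en-1-yl]-2,4,6-tris(methoxymethoxy)phenyl](phenyl)methanone
Conditions: 30% H2O2, 3 M NaOH, THF, 0 °C → rt; Na2S2O3 quench
Reagents that add atoms: hydrogen peroxide, OO
Why: In this boronate oxidation, hydroperoxide adds to boron and C2' migrates from boron to oxygen with retention, so the R boronate should give the R carbinol, while the MOM ethers, the hindered diaryl ketone and the unactivated alkenes are inert to cold alkaline peroxide.

**Step 6**
Reactants: 10 tris-MOM (R)-carbinol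
Product: 11 [2,4,6-trihydroxy-3-[(2R)-2-hydroxy-7-methyl-3-methylideneoct-6-en-1-yl]phenyl](phenyl)methanone (CNP0149425.1)
Conditions: aq. HCl (ca. 0.5 M in the mixture), MeOH, rt, monitored and stopped at full conversion
Reagents that add atoms: none
Why: Acid-catalysed acetal exchange with methanol should cleave the three aryl MOM ethers as dimethoxymethane under conditions too dilute and cool to ionise the allylic carbinol or protonate the alkenes, so C2' is untouched.

**Compound list**

1 | 6-methylhept-5-en-2-one (sulcatone) | CC(=O)CCC=C(C)C | starting material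
2 | (E)-N'-(6-methylhept-5-en-2-ylidene)-2,4,6-triisopropylbenzenesulfonohydrazide | C/C(CCC=C(C)C)=N\NS(=O)(=O)c1c(C(C)C)cc(C(C)C)cc1C(C)C | intermediate
3 | 2,4,6-trihydroxybenzophenone | O=C(c1ccccc1)c1c(O)cc(O)cc1O | starting material
4 | phenyl[2,4,6-tris(methoxymethoxy)phenyl]methanone | COCOc1cc(OCOC)c(C(=O)c2ccccc2)c(OCOC)c1 | intermediate
5 | [3-bromo-2,4,6-tris(methoxymethoxy)phenyl](phenyl)methanone | COCOc1cc(OCOC)c(C(=O)c2ccccc2)c(OCOC)c1Br | intermediate
6 | vinylboronic acid pinacol ester | C=CB1OC(C)(C)C(C)(C)O1 | starting material
7 | (6-methylhepta-1,5-dien-2-yl)lithium | [Li]C(=C)CCC=C(C)C | intermediate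
8 | lithium (6-methylhepta-1,5-dien-2-yl)(vinyl)(pinacolato)borate | [Li+].C=C[B-]1(OC(C)(C)C(C)(C)O1)C(=C)CCC=C(C)C | intermediate
9 | [3-[(2R)-7-methyl-3-methylidene-2-(4,4,5,5-tetramethyl-1,3,2-dioxaborolan-2-yl)oct-6-en-1-yl]-2,4,6-tris(methoxymethoxy)phenyl](phenyl)methanone | C=C(CCC=C(C)C)[C@H](B1OC(C)(C)C(C)(C)O1)Cc1c(OCOC)cc(OCOC)c(C(=O)c2ccccc2)c1OCOC | intermediate
10 | [3-[(2R)-2-hydroxy-7-methyl-3-methylideneoct-6-en-1-yl]-2,4,6-tris(methoxymethoxy)phenyl](phenyl)methanone | C=C(CCC=C(C)C)[C@H](O)Cc1c(OCOC)cc(OCOC)c(C(=O)c2ccccc2)c1OCOC | intermediate
11 | [2,4,6-trihydroxy-3-[(2R)-2-hydroxy-7-methyl-3-methylideneoct-6-en-1-yl]phenyl](phenyl)methanone | C=C(CCC=C(C)C)[C@H](O)Cc1c(O)cc(O)c(C(=O)c2ccccc2)c1O | target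

**Step count**

Total step count: 6. Longest linear sequence: 5 steps (3 → 4 → 5 → 9 → 10 → 11); the arm from 1 through 2 joins at step 4.

**Steps most likely to fail**

1. Step 4. The reaction type is known, but a di-ortho-alkoxy aryl bromide carrying a ketone has not been tried in it.
   - What may go wrong: oxidative addition into the C–Br bond flanked by two alkoxy groups may be slow; direct transfer of an alkenyl group from boron to palladium may compete with the metallate shift; bromide or the arenesulfinate from the Shapiro reaction may bind palladium and inhibit the catalyst; enantioface selection may erode with the hindered aryl group; a butyl group may be transferred if n-BuLi is overdosed.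
   - Fallback, from 5, returning at 10: Stille coupling with allyltributylstannane (Pd(PPh3)4, toluene, 110 °C), which carries no chiral ligand and can be forced thermally, would give phenyl[3-(prop-2-en-1-yl)-2,4,6-tris(methoxymethoxy)phenyl]methanone F1. Oxidative cleavage of its alkene (OsO4 cat., NaIO4, 2,6-lutidine, dioxane/H2O) would give [3-benzoyl-2,4,6-tris(methoxymethoxy)phenyl]acetaldehyde F2. Alkenyllithium 7 (from 2 and n-BuLi as in step 4), converted to its organocerium reagent with CeCl3, should add to the aldehyde at −78 °C and leave the hindered diaryl ketone alone, giving racemic [3-(2-hydroxy-7-methyl-3-methylideneoct-6-en-1-yl)-2,4,6-tris(methoxymethoxy)phenyl](phenyl)methanone F3. Dess–Martin oxidation would give 1-[3-benzoyl-2,4,6-tris(methoxymethoxy)phenyl]-7-methyl-3-methylideneoct-6-en-2-one F4, used at once. Corey–Bakshi–Shibata reduction with (S)-2-methyl-CBS-oxazaborolidine and catecholborane at −78 °C, the alkenyl group acting as the large substituent, is expected to give R carbinol 10.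

2. Step 6.
   - What may go wrong: the acid may ionise the allylic carbinol or protonate an alkene, followed by capture by a neighbouring phenol (chroman or dihydrobenzofuran formation) or by methanol, or by loss of configuration at C2'.
   - Fallback, from 10, returning at 11: the Brønsted acid is avoided altogether. TMSOTf and 2,2'-bipyridyl in MeCN (0 °C → rt) should convert the three aryl MOM ethers into aryl trimethylsilyl ethers and silylate the carbinol, giving [3-[(2R)-7-methyl-3-methylidene-2-(trimethylsilyloxy)oct-6-en-1-yl]-2,4,6-tris(trimethylsilyloxy)phenyl](phenyl)methanone F5. Brief stirring with dilute aqueous citric acid in THF would then hydrolyse the four silyl ethers to 11.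

3. Step 3.
   - What may go wrong: a second bromination at the other activated ring position may compete, or a trace of HBr may remove a MOM group and leave a chelated phenol.
   - Fallback, from 3, returning at 5: the order of bromination and protection is reversed. NBS (1.0 equiv, THF, −78 → 0 °C) on the free triphenol 3, whose ring is deactivated by the coplanar, doubly hydrogen-bonded carbonyl and carries no acetal that could be lost, should give (3-bromo-2,4,6-trihydroxyphenyl)(phenyl)methanone F6. NaH and MOMCl in DMF, as in step 2, would then give 5.

**Further compounds**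

F1 | step 4 | phenyl[3-(prop-2-en-1-yl)-2,4,6-tris(methoxymethoxy)phenyl]methanone | C=CCc1c(OCOC)cc(OCOC)c(C(=O)c2ccccc2)c1OCOC
F2 | step 4 | [3-benzoyl-2,4,6-tris(methoxymethoxy)phenyl]acetaldehyde | O=CCc1c(OCOC)cc(OCOC)c(C(=O)c2ccccc2)c1OCOC
F3 | step 4 | racemic [3-(2-hydroxy-7-methyl-3-methylideneoct-6-en-1-yl)-2,4,6-tris(methoxymethoxy)phenyl](phenyl)methanone | C=C(CCC=C(C)C)C(O)Cc1c(OCOC)cc(OCOC)c(C(=O)c2ccccc2)c1OCOC
F4 | step 4 | 1-[3-benzoyl-2,4,6-tris(methoxymethoxy)phenyl]-7-methyl-3-methylideneoct-6-en-2-one | C=C(CCC=C(C)C)C(=O)Cc1c(OCOC)cc(OCOC)c(C(=O)c2ccccc2)c1OCOC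
F5 | step 6 | [3-[(2R)-7-methyl-3-methylidene-2-(trimethylsilyloxy)oct-6-en-1-yl]-2,4,6-tris(trimethylsilyloxy)phenyl](phenyl)methanone | C=C(CCC=C(C)C)[C@H](O[Si](C)(C)C)Cc1c(O[Si](C)(C)C)cc(O[Si](C)(C)C)c(C(=O)c2ccccc2)c1O[Si](C)(C)C
F6 | step 3 | (3-bromo-2,4,6-trihydroxyphenyl)(phenyl)methanone | O=C(c1ccccc1)c1c(O)cc(O)c(Br)c1O
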